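## Structural features

Astepyrazinoxide (19) is a 1-hydroxypyrazin-2(1H)-one, a cyclic hydroxamic acid, whose ring atoms are N1(OH), C2(=O), C3(CH3), N4, C5(OCH3) and C6. C6 is joined through one CH2 group to C3' of an indole (primed numbers), and the indole carries a 3-methylbut-2-en-1-yl (prenyl) chain at C7', next to the free N1'–H. The molecule has no stereocentre and no stereogenic double bond, so no two stereocentres stand next to each other and nothing has to be controlled in space. The fragile parts are the N–O bond with its acidic, metal-binding N–OH, the lactim ether at C5, the electron-rich 3-alkylindole (oxidants, hard electrophiles, strong acid) and the trisubstituted prenyl alkene (protic acid can hydrate it or close it onto N1'; oxidants and hydrogenation also attack it). The real difficulty is regiochemistry and chemoselectivity: four different substituents must be placed around the ring, the two amide-type oxygens must be told apart (one stays C2=O, the other becomes OCH3), and N1 must carry oxygen. The ring must also reach the aromatic level without an oxidant that indole or prenyl would not survive. The key step uses the fact that C6 is flanked by N1 and the side-chain CH2: in the tautomer with an exocyclic C6=CH bond, C6 is an enamide carbon, the dehydration product of a ketone and an N–H. The N1–C6 bond can therefore come from a hydroxamate N–H and the ketone of an (indol-3-yl)pyruvoyl amide, and the C3–H of an alanine unit later supplies the proton that is moved to the exocyclic carbon to aromatise the ring.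

## Logic of the disconnections

19 to 18: only the O–C bond of an allyl group on the oxygen of N1 is cut. The free N–OH is acidic, binds metals and would itself be methylated by an oxonium salt, so it is carried masked; allyl comes off with zerovalent palladium and an amine, without acid, oxidant or hydrogen. The demand is that the deallylation leaves the prenyl alkene and the lactim ether untouched.

18 to 16: the O–CH3 bond at C5 is cut and one hydrogen is moved back from the side-chain CH2 to C3, which turns the aromatic ring into a 6-ylidene-2,5-dioxopiperazine of the same oxidation level. In 16 the two carbonyls differ: C5=O belongs to an N–H lactam and can be O-alkylated, whereas C2=O belongs to the N-alkoxy amide and cannot give a neutral lactim ether. The gain is aromatisation without an oxidant; the demand is O-selective methylation beside a free indole and a clean base-mediated proton shift through 17.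

16 to 14: the N1–C6 bond is cut and water is added across C6=CH, which opens the only new ring and leaves an acyclic keto amide held together by amide bonds. The cut belongs here because C6 of 16 is at the ketone level and N1 is a hydroxamate N–H, so the bond is a condensation. The demand is closure through nitrogen and not through the hydroxamate carbonyl oxygen, dehydration towards the side chain, and conditions that indole, prenyl and allyl groups tolerate.

14 to 9 and 13: the N4–C5 amide bond is cut, dividing the chain into an α-keto acid that carries the whole indole part and an amino hydroxamate of similar size. The gain is convergence; the demand is an amide coupling in which an enolisable, air-sensitive α-keto acid is activated beside a free hydroxamate N–H.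

13 to 12, then to 10 and 11: the carbamate on N4 is restored and the C2–N1 hydroxamate bond is cut. Both are routine peptide operations; the S centre of 10 is carried only because this is the cheapest form, since step 9 erases it. The demand is acylation at the nitrogen of 11 and an acidolysis that spares the O-allyl group.

9 to 7, then to 5 and 6: the bond between the side-chain carbon and C6 is cut as a C=C bond, so that 6 supplies C5 and C6 and 5 supplies the indole with its CH carbon. The azlactone is the shortest access to an arylpyruvic acid and its hydrolysis needs only base, which the prenyl group tolerates. The demand is that the vinylogous-amide aldehyde 5 becomes electrophilic enough (it is N-acetylated in the flask) and that 9 is kept from air.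

5 to 3: the C3'–CHO bond is cut, because electrophilic formylation of an indole goes to C3' by itself. The demand is that the electrophile ignores the prenyl alkene and that no aqueous acid is used in the work-up.

3 to 1 and 2: the C7'–CH2 bond between an sp2 and an allylic sp3 carbon is cut, leading to a commercial 7-haloindole and an allylboron reagent. The demand is allyl transfer through the unsubstituted terminus, so that the prenyl and not the 1,1-dimethylallyl isomer forms, with the N–H unprotected.

## Other disconnections considered

Alternative 1: Larock heteroannulation.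
- **Cut:** through the pyrrole ring of the indole at C3a'–C3' and N1'–C2'. This gives 2-bromo-6-(3-methylbut-2-en-1-yl)aniline A2 and the complete, O-protected pyrazinone 5-methoxy-1-[(4-methoxybenzyl)oxy]-3-methyl-6-[3-(triethylsilyl)prop-2-yn-1-yl]pyrazin-2(1H)-one A3.
- **Forward key step:** with Pd(OAc)2, P(t-Bu)3 and K2CO3 the alkyne would insert into the aryl–palladium bond so that the aryl carbon bonds to the alkyne carbon bearing the CH2 group and the bulky silyl group ends next to nitrogen. C–N reductive elimination would then close the ring to the 2'-triethylsilyl O-(4-methoxybenzyl) derivative of the target A1.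
- **In its favour:** it is the most convergent plan, the silyl group dictates the regiochemistry of insertion, and the prenyl position is fixed in A2. The sensitive indole appears only at the end, so O-methylation is done on a robust monocycle and no air-sensitive indolylpyruvic acid is handled. On these points it is better than the chosen plan.
- **Against it here:**
  - It does not say how the N-alkoxypyrazinone ring of A3 is made, so the central problem is only moved into a fragment that still needs its own ring synthesis.
  - An O-allyl group cannot be used because zerovalent palladium would remove it. The 4-methoxybenzyl group that replaces it must leave under acid or oxidation beside the prenyl alkene and the indole.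
  - The propargylic CH2 of A3 can isomerise to the allene under hot carbonate.
  - A1 still needs protodesilylation and deprotection.
- **Comparison:** on structure, A1 holds the whole skeleton but two groups too many, whereas 16 has the right substituents at the right oxidation level. On mechanism, a silyl-directed carbopalladation is the equal of the cyclodehydration in soundness. On step economy, the end games are about equal, but the separate syntheses of A2 and A3 would make the total clearly longer than ten steps.

Alternative 2: amidofuran Diels–Alder.
- **Cut:** through the benzene ring of the indole at C7a'–C3a' and C5'–C4', so that the carbocycle is built from a furan.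
- **Forward key step:** tert-butyl N-(but-3-en-1-yl)-N-[3-(3-methylbut-2-en-1-yl)furan-2-yl]carbamate A5 would undergo a thermal intramolecular [4+2] cycloaddition. The oxygen bridge would be opened by the nitrogen lone pair and water lost, giving tert-butyl 7-(3-methylbut-2-en-1-yl)indoline-1-carboxylate A4.
- **In its favour:** the prenyl group rides on C3 of the furan and must end at C7', no transition metal or allyl–metal species is involved, and two C–C bonds and an aromatic ring form in one operation. In certainty of the prenyl position it is better than step 1 of the chosen plan, where α- against γ-coupling must be controlled.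
- **Against it here:**
  - It solves a problem that a commercial 7-haloindole already solves.
  - A4 is only a precursor of 3 and still needs carbamate removal and dehydrogenation of the indoline by an oxidant beside the prenyl group, after which all of steps 2 to 10 remain.
  - A5 itself needs a multistep furan synthesis.
  - The thermolysis temperature invites ene-type side reactions of the prenyl alkene.
- **Comparison:** on structure, A4 contains none of the pyrazinone and not the linking CH2. On mechanism, the cascade is as sound as the chosen key step but addresses the easy half of the molecule. On step economy, it replaces one step (1 to 3) by at least six; it would serve only as a second source of 3.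

Alternative 3: isocyanide cascade.
- **Cut:** two ring bonds at once, C5–C6 and N1–C2. This leads back to 2-[7-(3-methylbut-2-en-1-yl)-1H-indol-3-yl]acetaldehyde O-allyl oxime A7 and potassium 2-isocyanopropanoate A8.
- **Forward key step:** ZnCl2 activates the oxime ether of A7 and the isocyanide carbon adds to its carbon. The nitrilium ion is trapped by the carboxylate as an oxazol-5(4H)-one, and the N-alkoxyamine nitrogen opens this by Mumm-type acyl transfer. The product would be 1-(allyloxy)-3-methyl-6-{[7-(3-methylbut-2-en-1-yl)-1H-indol-3-yl]methyl}piperazine-2,5-dione A6 as a mixture of diastereomers.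
- **In its favour:** two skeletal bonds and the ring form in one operation from two small components, the N–O bond is already present in the oxime, and no keto acid is handled. In bond-forming efficiency and convergence it is better than the chosen plan, whose key step forms one bond.
- **Against it here:**
  - A6 is two hydrogens richer than 16, so after O-methylation a dehydrogenation is unavoidable, and the oxidant would meet the indole, its side-chain CH2 and the prenyl alkene.
  - O-alkyl oximes are weak electrophiles towards isocyanides, and the Lewis acid needed can also engage the indole.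
  - α-Isocyano carboxylates are labile.
  - The aldehyde class behind A7 is unstable.
- **Comparison:** on structure, A6 has the skeleton and protecting group of 16 but the wrong oxidation level at C6. On mechanism, the cascade has several stages that must each beat a side reaction (for example hydration of the nitrilium ion), whereas the cyclodehydration has one equilibrium and one irreversible exit. On step economy, the step count to the ring is about equal, but the extra oxidation makes the end longer and riskier.

Key step: step 8

Remarks on the chemistry:
- The structures of 14 and 16 are consistent (S at C3 from L-alanine; exocyclic alkene written Z, N1 and indole on the same side) and need no correction. 16 is assumed to form mainly as the Z isomer; an E/Z mixture would serve equally, because step 9 removes the geometry.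
- One point in the selectivity argument for the key step is corrected: the carbonyl oxygen of the hydroxamate would also close a six-membered ring, so ring size alone does not secure N-closure. N-selectivity rests on the reversibility of that O-adduct and the irreversible dehydration of the N-adduct.
- The indole nitrogen is left unprotected because the hot hydroxide of step 4 would strip any acyl or carbamate group, and the later steps are argued to tolerate the N–H. Allyl is kept on the hydroxamate oxygen because it survives PPTS, the oxonium salt and DBU.

## Route

Step 1
Reactants: 1 7-bromo-1H-indole; 2 4,4,5,5-tetramethyl-2-(3-methylbut-2-en-1-yl)-1,3,2-dioxaborolane (prenylboronic acid pinacol ester)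
Product: 3 7-(3-methylbut-2-en-1-yl)-1H-indole
Conditions: PdCl2(IPent)(3-chloropyridine) (2 mol %; IPent = 1,3-bis[2,6-di(pentan-3-yl)phenyl]imidazol-2-ylidene), 5 M aq KOH, THF, 70 °C
Reagents that add atoms: none
Why: Suzuki–Miyaura sp2–sp3 coupling of an aryl bromide with an allylboronate; with the very bulky carbene ligand the σ-allyl palladium intermediate should equilibrate to the less hindered primary isomer before reductive elimination, giving the prenyl (α) and not the 1,1-dimethylallyl (γ) product, and the free indole N–H is tolerated under aqueous hydroxide.

Step 2
Reactants: 3 7-(3-methylbut-2-en-1-yl)-1H-indole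
Product: 5 7-(3-methylbut-2-en-1-yl)-1H-indole-3-carbaldehyde, via iminium chloride 4 (not isolated)
Conditions: POCl3, DMF, 0 °C to rt; then 2 M aq NaOH, 0 °C to rt
Reagents that add atoms: N,N-dimethylformamide, CN(C)C=O (formyl carbon); water, O (carbonyl oxygen)
Why: Vilsmeier–Haack formylation; the chloroiminium ion attacks C3', the most nucleophilic position of the indole, while the isolated trisubstituted alkene is too weak a nucleophile to compete at 0 °C, and basic hydrolysis of 4 keeps aqueous acid away from the prenyl group.

Step 3
Reactants: 5 7-(3-methylbut-2-en-1-yl)-1H-indole-3-carbaldehyde; 6 N-acetylglycine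
Product: 7 (4Z)-4-{[1-acetyl-7-(3-methylbut-2-en-1-yl)-1H-indol-3-yl]methylidene}-2-methyl-1,3-oxazol-5(4H)-one
Conditions: Ac2O, NaOAc, 100 °C
Reagents that add atoms: acetic anhydride, CC(=O)OC(C)=O (N1'-acetyl group)
Why: Erlenmeyer–Plöchl azlactone synthesis; Ac2O cyclodehydrates 6 to 2-methyloxazol-5(4H)-one, whose C4 carbanion condenses with the aldehyde, and concurrent N1'-acetylation removes the vinylogous-amide deactivation of the formyl group. The thermodynamically preferred Z alkene is expected, and its geometry is irrelevant later.

Step 4
Reactants: 7 (4Z)-4-{[1-acetyl-7-(3-methylbut-2-en-1-yl)-1H-indol-3-yl]methylidene}-2-methyl-1,3-oxazol-5(4H)-one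
Product: 9 3-[7-(3-methylbut-2-en-1-yl)-1H-indol-3-yl]-2-oxopropanoic acid, via sodium acetamidoacrylate 8 (not isolated)
Conditions: degassed 2 M aq NaOH, 1,4-dioxane, 100 °C, Ar; then 2 M HCl to pH 2, 0 °C; used at once
Reagents that add atoms: water, O (as hydroxide; ketone oxygen and one carboxyl oxygen)
Why: Alkaline hydrolysis of an azlactone to an arylpyruvic acid; hydroxide opens the oxazolone and removes the N1'-acetyl group to give 8, then hydrolysis of the acetamide leaves an enamine that tautomerises to the imine and loses ammonia. Only base is used, so the prenyl alkene is safe, and exclusion of oxygen protects the enol-rich keto acid.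

Step 5
Reactants: 10 N-(tert-butoxycarbonyl)-L-alanine; 11 O-allylhydroxylamine hydrochloride
Product: 12 tert-butyl N-[(2S)-1-(allyloxyamino)-1-oxopropan-2-yl]carbamate
Conditions: EDC·HCl, HOBt, N-methylmorpholine, CH2Cl2, 0 °C to rt
Reagents that add atoms: none
Why: Carbodiimide/HOBt amide coupling; the α-effect nitrogen of the alkoxyamine is acylated cleanly, and the urethane-protected acid resists oxazolone formation, so the S centre is retained (although its configuration is not needed in the end).

Step 6
Reactants: 12 tert-butyl N-[(2S)-1-(allyloxyamino)-1-oxopropan-2-yl]carbamate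
Product: 13 (2S)-N-(allyloxy)-2-aminopropanamide hydrochloride
Conditions: 4 M HCl in 1,4-dioxane, rt
Reagents that add atoms: hydrogen chloride, Cl (chloride of the salt)
Why: Acidolytic removal of the Boc group by loss of the tert-butyl cation and decarboxylation; the O-allyl hydroxamate is inert to anhydrous HCl at room temperature, and the amine is stored as its salt.

Step 7
Reactants: 9 3-[7-(3-methylbut-2-en-1-yl)-1H-indol-3-yl]-2-oxopropanoic acid; 13 (2S)-N-(allyloxy)-2-aminopropanamide hydrochloride
Product: 14 N-[(2S)-1-(allyloxyamino)-1-oxopropan-2-yl]-3-[7-(3-methylbut-2-en-1-yl)-1H-indol-3-yl]-2-oxopropanamide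
Conditions: EDC·HCl, HOAt, N-methylmorpholine, DMF, 0 °C to rt
Reagents that add atoms: none
Why: Amide coupling through the HOAt active ester; the primary amine released from 13 is far more nucleophilic than the hydroxamate N–H or the enol oxygen, and any imine formed reversibly at the ketone is hydrolysed on aqueous work-up.

Step 8
Reactants: 14 N-[(2S)-1-(allyloxyamino)-1-oxopropan-2-yl]-3-[7-(3-methylbut-2-en-1-yl)-1H-indol-3-yl]-2-oxopropanamide
Product: 16 (3S,6Z)-1-(allyloxy)-3-methyl-6-{[7-(3-methylbut-2-en-1-yl)-1H-indol-3-yl]methylidene}piperazine-2,5-dione, via cyclic hemiaminal 15 (not isolated)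
Conditions: PPTS (0.2 equiv), 4 Å molecular sieves, toluene, 80 °C
Reagents that add atoms: none
Why: This is an acid-catalysed intramolecular condensation of an amide-type N–H with a ketone, the reaction type by which N-(α-ketoacyl) amino acid amides give 3-ylidene-2,5-dioxopiperazines and by which α-amino hydroxamic acids condense with 1,2-dicarbonyl compounds to cyclic hydroxamic acids. PPTS returns the enol of 14 to the keto form and activates the ketone, which the adjacent amide carbonyl already makes electrophilic, and the hydroxamate nitrogen N1 adds in a 6-exo-trig closure to give hemiaminal 15. Water can be lost from 15 only towards the side-chain CH2, since C6 has no other β-hydrogen, and this gives the enamide conjugated with the indole; the sieves remove water and pull all equilibria to 16. No lasting stereocentre is made: the C6 centre of 15 disappears on dehydration, the alkene is expected mainly Z, and both the geometry and the alanine-derived C3 centre are erased in step 9. The selectivity needed is N- over O-closure: N4 could only form a three-membered ring and the allyloxy oxygen is a non-nucleophilic ether, but the hydroxamate carbonyl oxygen could also close a six-membered ring to a cyclic imidate. That adduct cannot dehydrate to a neutral conjugated product and reverts, so N-closure followed by irreversible dehydration is the thermodynamic exit. PPTS at 80 °C is mild enough for the prenyl alkene, the allyl ether and the unprotected indole.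

Step 9
Reactants: 16 (3S,6Z)-1-(allyloxy)-3-methyl-6-{[7-(3-methylbut-2-en-1-yl)-1H-indol-3-yl]methylidene}piperazine-2,5-dione
Product: 18 1-(allyloxy)-5-methoxy-3-methyl-6-{[7-(3-methylbut-2-en-1-yl)-1H-indol-3-yl]methyl}pyrazin-2(1H)-one, via lactim ether 17 (not isolated)
Conditions: Me3OBF4, CH2Cl2, 0 °C to rt; aq NaHCO3 work-up; then DBU (cat.), THF, rt
Reagents that add atoms: trimethyloxonium tetrafluoroborate, C[O+](C)C.F[B-](F)(F)F (O-methyl group)
Why: O-Alkylation of a secondary lactam by a trialkyloxonium salt gives the lactim ether; only C5=O belongs to an N–H lactam, and push–pull conjugation with the indole makes it the most nucleophilic oxygen, whereas C2=O sits in an N-alkoxy-N-alkenyl amide. DBU then removes the C3 proton (α to C2=O and to N4=C5) and reprotonation at the exocyclic carbon gives the aromatic pyrazinone, a prototropic shift driven by aromatisation that is known for O-alkylated arylidene dioxopiperazines.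

Step 10
Reactants: 18 1-(allyloxy)-5-methoxy-3-methyl-6-{[7-(3-methylbut-2-en-1-yl)-1H-indol-3-yl]methyl}pyrazin-2(1H)-one
Product: 19 astepyrazinoxide, 1-hydroxy-5-methoxy-3-methyl-6-{[7-(3-methylbut-2-en-1-yl)-1H-indol-3-yl]methyl}pyrazin-2(1H)-one
Conditions: Pd(PPh3)4 (5 mol %), morpholine, THF, rt; work-up at pH 4
Reagents that add atoms: none
Why: Tsuji–Trost-type deallylation; zerovalent palladium ionises the O–allyl bond, the pyrazinone N-oxide anion being a good leaving group, and morpholine captures the π-allyl complex. The prenyl group has no leaving group and the lactim ether is untouched.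

## Compound list

1 | 7-bromo-1H-indole | Brc1cccc2cc[nH]c12 | starting material
2 | 4,4,5,5-tetramethyl-2-(3-methylbut-2-en-1-yl)-1,3,2-dioxaborolane | CC(C)=CCB1OC(C)(C)C(C)(C)O1 | starting material
3 | 7-(3-methylbut-2-en-1-yl)-1H-indole | CC(C)=CCc1cccc2cc[nH]c12 | intermediate
4 | N,N-dimethyl-1-[7-(3-methylbut-2-en-1-yl)-1H-indol-3-yl]methaniminium chloride | C[N+](C)=Cc1c[nH]c2c(CC=C(C)C)cccc12.[Cl-] | intermediate
5 | 7-(3-methylbut-2-en-1-yl)-1H-indole-3-carbaldehyde | O=Cc1c[nH]c2c(CC=C(C)C)cccc12 | intermediate
6 | N-acetylglycine | CC(=O)NCC(=O)O | starting material
7 | (4Z)-4-{[1-acetyl-7-(3-methylbut-2-en-1-yl)-1H-indol-3-yl]methylidene}-2-methyl-1,3-oxazol-5(4H)-one | CC1=N/C(=C\c2cn(C(C)=O)c3c(CC=C(C)C)cccc23)C(=O)O1 | intermediate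
8 | sodium (2Z)-2-acetamido-3-[7-(3-methylbut-2-en-1-yl)-1H-indol-3-yl]prop-2-enoate | CC(=O)N/C(=C\c1c[nH]c2c(CC=C(C)C)cccc12)C(=O)[O-].[Na+] | intermediate
9 | 3-[7-(3-methylbut-2-en-1-yl)-1H-indol-3-yl]-2-oxopropanoic acid (keto form drawn; largely enol) | O=C(O)C(=O)Cc1c[nH]c2c(CC=C(C)C)cccc12 | intermediate
10 | N-(tert-butoxycarbonyl)-L-alanine (S) | C[C@H](NC(=O)OC(C)(C)C)C(=O)O | starting material
11 | O-allylhydroxylamine hydrochloride | C=CCON.Cl | starting material
12 | tert-butyl N-[(2S)-1-(allyloxyamino)-1-oxopropan-2-yl]carbamate | C=CCONC(=O)[C@H](C)NC(=O)OC(C)(C)C | intermediate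
13 | (2S)-N-(allyloxy)-2-aminopropanamide hydrochloride | C=CCONC(=O)[C@H](C)N.Cl | intermediate
14 | N-[(2S)-1-(allyloxyamino)-1-oxopropan-2-yl]-3-[7-(3-methylbut-2-en-1-yl)-1H-indol-3-yl]-2-oxopropanamide | C=CCONC(=O)[C@H](C)NC(=O)C(=O)Cc1c[nH]c2c(CC=C(C)C)cccc12 | intermediate
15 | (3S)-1-(allyloxy)-6-hydroxy-3-methyl-6-{[7-(3-methylbut-2-en-1-yl)-1H-indol-3-yl]methyl}piperazine-2,5-dione (both C6 epimers) | C=CCON1C(=O)[C@H](C)NC(=O)C1(O)Cc1c[nH]c2c(CC=C(C)C)cccc12 | intermediate
16 | (3S,6Z)-1-(allyloxy)-3-methyl-6-{[7-(3-methylbut-2-en-1-yl)-1H-indol-3-yl]methylidene}piperazine-2,5-dione | C=CCON1C(=O)[C@H](C)NC(=O)/C1=C/c1c[nH]c2c(CC=C(C)C)cccc12 | intermediate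
17 | (3S,6Z)-1-(allyloxy)-5-methoxy-3-methyl-6-{[7-(3-methylbut-2-en-1-yl)-1H-indol-3-yl]methylidene}-3,6-dihydropyrazin-2(1H)-one | C=CCON1C(=O)[C@H](C)N=C(OC)/C1=C/c1c[nH]c2c(CC=C(C)C)cccc12 | intermediate
18 | 1-(allyloxy)-5-methoxy-3-methyl-6-{[7-(3-methylbut-2-en-1-yl)-1H-indol-3-yl]methyl}pyrazin-2(1H)-one | COc1nc(C)c(=O)n(OCC=C)c1Cc1c[nH]c2c(CC=C(C)C)cccc12 | intermediate
19 | astepyrazinoxide, 1-hydroxy-5-methoxy-3-methyl-6-{[7-(3-methylbut-2-en-1-yl)-1H-indol-3-yl]methyl}pyrazin-2(1H)-one (no stereocentre) | COc1nc(C)c(=O)n(O)c1Cc1c[nH]c2c(CC=C(C)C)cccc12 | target

## Step count and least certain steps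

Total number of steps: 10. Longest linear sequence: 8 steps (steps 1, 2, 3, 4, 7, 8, 9 and 10, from 1 to 19); the branch from 10 and 11 (steps 5 and 6) joins at step 7.

Step 8 (key step). What may go wrong: the closure may stall, either because 14 rests as its indole-conjugated enol and the neutral hydroxamate nitrogen adds too slowly, or because the sequence stops at the hemiaminal or at the reversible O-closed imidate; prolonged heating with acid could then degrade the indole. Fallback, from 14 back to 16: bond formation and dehydration are separated and the nucleophile is changed to the hydroxamate anion. K2CO3 or Et3N in MeCN at rt deprotonates the hydroxamate (pKa about 9 to 10), and the N-anion adds to the ketone to give 15, which is isolated as a mixture of C6 epimers. MsCl and Et3N (CH2Cl2, 0 °C) then convert the tertiary hydroxyl into a leaving group, and elimination through the N-acyl-N-alkoxyiminium ion gives 16 under non-equilibrating conditions. New compounds on this way: none F0.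

Step 1. What may go wrong: loss of regiocontrol in the allyl transfer (reductive elimination through the substituted terminus, giving the 1,1-dimethylallyl isomer), or protodeboronation of 2 before transmetalation. Fallback, from 1 back to 3, with polar instead of palladium chemistry: 1 is deprotonated with KH (THF, 0 °C) and treated with t-BuLi (2 equiv, −78 °C) to give 7-lithio-1-potassioindole F1. This is alkylated at carbon with prenyl bromide (1 equiv, −78 °C); the aryl–lithium bond is far more nucleophilic than the delocalised indolide nitrogen, and SN2 attack at the unhindered CH2 gives the linear isomer 3.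

Step 4. What may go wrong: oxidative degradation of the enolate of the keto acid by traces of air during the hot alkaline hydrolysis and the isolation, or incomplete cleavage of the acetamide. Fallback, from 5 back to 14 (it bypasses steps 3, 4 and 7), carrying the ketone as a carbamate-protected enamine:
- 5 is converted with Boc2O and DMAP (MeCN) into tert-butyl 3-formyl-7-(3-methylbut-2-en-1-yl)-1H-indole-1-carboxylate F2.
- Horner–Wadsworth–Emmons olefination with methyl 2-[(tert-butoxycarbonyl)amino]-2-(dimethoxyphosphoryl)acetate and DBU (CH2Cl2) gives methyl (2Z)-2-[(tert-butoxycarbonyl)amino]-3-[1-(tert-butoxycarbonyl)-7-(3-methylbut-2-en-1-yl)-1H-indol-3-yl]prop-2-enoate F3.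
- LiOH in THF/MeOH/H2O at 40 °C saponifies the ester and removes the indole carbamate, giving the stable dehydroamino acid (2Z)-2-[(tert-butoxycarbonyl)amino]-3-[7-(3-methylbut-2-en-1-yl)-1H-indol-3-yl]prop-2-enoic acid F4.
- EDC/HOAt coupling with 13 gives tert-butyl N-[(1Z)-3-{[(2S)-1-(allyloxyamino)-1-oxopropan-2-yl]amino}-1-[7-(3-methylbut-2-en-1-yl)-1H-indol-3-yl]-3-oxoprop-1-en-2-yl]carbamate F5.
- Brief TFA/CH2Cl2 at 0 °C followed by aqueous NaHCO3 removes the enamine carbamate; the free enamine tautomerises to the imine and hydrolyses to 14.

Step 7. What may go wrong: during carbodiimide activation the α-keto acid may acylate itself through its enol oxygen and oligomerise, or condense with the amine at the ketone, so that little of the active ester reaches the amide. Fallback, from 9 back to 14, with the ketone masked as a silyl enol ether: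
- 9 is persilylated with TBSCl and imidazole (DMF) to tert-butyldimethylsilyl (2Z)-2-[(tert-butyldimethylsilyl)oxy]-3-[7-(3-methylbut-2-en-1-yl)-1H-indol-3-yl]prop-2-enoate F6.
- Brief K2CO3 in MeOH/H2O at 0 °C cleaves only the silyl ester, giving (2Z)-2-[(tert-butyldimethylsilyl)oxy]-3-[7-(3-methylbut-2-en-1-yl)-1H-indol-3-yl]prop-2-enoic acid F7.
- This acid, which has neither a ketone nor a free enol, is coupled with 13 (EDC, HOAt) to (2Z)-N-[(2S)-1-(allyloxyamino)-1-oxopropan-2-yl]-2-[(tert-butyldimethylsilyl)oxy]-3-[7-(3-methylbut-2-en-1-yl)-1H-indol-3-yl]prop-2-enamide F8.
- TBAF buffered with AcOH (THF, 0 °C) releases 14.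

Step 9. What may go wrong: competing methylation of the electron-rich vinylindole by the hard oxonium ion, or acid-promoted closure of the prenyl group onto N1' by the HBF4 bound in the imidate salt before the work-up. Fallback, from 16 back to 18 through 17, with a soft electrophile on a silver imidate instead of a hard electrophile on the neutral lactam: Ag2CO3 and MeI in toluene in the dark. Silver bound at N4 should direct methylation to oxygen as it does for 2-pyridones, and methyl iodide without strong base does not alkylate indoles. The 17 so formed re-enters at the DBU stage of step 9 and gives 18. New compounds on this way: none F0.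

## Further compounds

F0 | step 8 | none | none
F1 | step 1 | 7-lithio-1-potassioindole | [Li]c1cccc2ccn([K])c12
F2 | step 4 | tert-butyl 3-formyl-7-(3-methylbut-2-en-1-yl)-1H-indole-1-carboxylate | CC(C)=CCc1cccc2c(C=O)cn(C(=O)OC(C)(C)C)c12
F3 | step 4 | methyl (2Z)-2-[(tert-butoxycarbonyl)amino]-3-[1-(tert-butoxycarbonyl)-7-(3-methylbut-2-en-1-yl)-1H-indol-3-yl]prop-2-enoate | COC(=O)/C(NC(=O)OC(C)(C)C)=C/c1cn(C(=O)OC(C)(C)C)c2c(CC=C(C)C)cccc12
F4 | step 4 | (2Z)-2-[(tert-butoxycarbonyl)amino]-3-[7-(3-methylbut-2-en-1-yl)-1H-indol-3-yl]prop-2-enoic acid | OC(=O)/C(NC(=O)OC(C)(C)C)=C/c1c[nH]c2c(CC=C(C)C)cccc12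
F5 | step 4 | tert-butyl N-[(1Z)-3-{[(2S)-1-(allyloxyamino)-1-oxopropan-2-yl]amino}-1-[7-(3-methylbut-2-en-1-yl)-1H-indol-3-yl]-3-oxoprop-1-en-2-yl]carbamate | C=CCONC(=O)[C@H](C)NC(=O)/C(NC(=O)OC(C)(C)C)=C/c1c[nH]c2c(CC=C(C)C)cccc12
F6 | step 7 | tert-butyldimethylsilyl (2Z)-2-[(tert-butyldimethylsilyl)oxy]-3-[7-(3-methylbut-2-en-1-yl)-1H-indol-3-yl]prop-2-enoate | CC(C)=CCc1cccc2c(/C=C(\O[Si](C)(C)C(C)(C)C)C(=O)O[Si](C)(C)C(C)(C)C)c[nH]c12
F7 | step 7 | (2Z)-2-[(tert-butyldimethylsilyl)oxy]-3-[7-(3-methylbut-2-en-1-yl)-1H-indol-3-yl]prop-2-enoic acid | CC(C)=CCc1cccc2c(/C=C(\O[Si](C)(C)C(C)(C)C)C(=O)O)c[nH]c12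
F8 | step 7 | (2Z)-N-[(2S)-1-(allyloxyamino)-1-oxopropan-2-yl]-2-[(tert-butyldimethylsilyl)oxy]-3-[7-(3-methylbut-2-en-1-yl)-1H-indol-3-yl]prop-2-enamide | C=CCONC(=O)[C@H](C)NC(=O)/C(O[Si](C)(C)C(C)(C)C)=C/c1c[nH]c2c(CC=C(C)C)cccc12
F0 | step 9 | none | none
A1 | alternative 1 | 5-methoxy-1-[(4-methoxybenzyl)oxy]-3-methyl-6-{[7-(3-methylbut-2-en-1-yl)-2-(triethylsilyl)-1H-indol-3-yl]methyl}pyrazin-2(1H)-one | COc1nc(C)c(=O)n(OCc2ccc(OC)cc2)c1Cc1c([Si](CC)(CC)CC)[nH]c2c(CC=C(C)C)cccc12
A2 | alternative 1 | 2-bromo-6-(3-methylbut-2-en-1-yl)aniline | CC(C)=CCc1cccc(Br)c1N
A3 | alternative 1 | 5-methoxy-1-[(4-methoxybenzyl)oxy]-3-methyl-6-[3-(triethylsilyl)prop-2-yn-1-yl]pyrazin-2(1H)-one | COc1nc(C)c(=O)n(OCc2ccc(OC)cc2)c1CC#C[Si](CC)(CC)CC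
A4 | alternative 2 | tert-butyl 7-(3-methylbut-2-en-1-yl)indoline-1-carboxylate | CC(C)=CCc1cccc2c1N(C(=O)OC(C)(C)C)CC2
A5 | alternative 2 | tert-butyl N-(but-3-en-1-yl)-N-[3-(3-methylbut-2-en-1-yl)furan-2-yl]carbamate | C=CCCN(C(=O)OC(C)(C)C)c1occc1CC=C(C)C
A6 | alternative 3 | 1-(allyloxy)-3-methyl-6-{[7-(3-methylbut-2-en-1-yl)-1H-indol-3-yl]methyl}piperazine-2,5-dione (mixture of diastereomers) | C=CCON1C(=O)C(C)NC(=O)C1Cc1c[nH]c2c(CC=C(C)C)cccc12
A7 | alternative 3 | 2-[7-(3-methylbut-2-en-1-yl)-1H-indol-3-yl]acetaldehyde O-allyl oxime | C=CCON=CCc1c[nH]c2c(CC=C(C)C)cccc12
A8 | alternative 3 | potassium 2-isocyanopropanoate | CC([N+]#[C-])C(=O)[O-].[K+]
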